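Ring B of the target (B1 O-aryl, B2 Br, B3 H, B4 Br, B5 Br, B6 OH) has its only hydrogen para to the hydroxyl and two bromines meta to it, a pattern that bromination of a phenol cannot produce. A removable amino group is therefore placed on B3 and the B2–Br and B4–Br bonds are disconnected. In a single operation bromine enters both carbons ortho to the nitrogen of an aniline whose B6 oxygen is masked as a mesylate, whose B5 already carries bromine and whose ring A (3,5-dibromo-2-methoxyphenyl) is complete. Diazotisation and reduction then remove the nitrogen, and the mesylate is cleaved last.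

Key step: step 8

Remark: the target is achiral, so no stereocentre has to be set. Ring A is numbered from the carbon bearing the diaryl ether oxygen (position 1) through the methoxy-bearing carbon (position 2), so its bromines sit on positions 3 and 5 and its hydrogens on positions 4 and 6; ring B is numbered as above.

Step 1
Reactants: 1 4-nitrocatechol (4-nitrobenzene-1,2-diol, 1.15 equiv); 2 2-fluorobenzaldehyde
Product: 3 2-(2-hydroxy-5-nitrophenoxy)benzaldehyde
Conditions: KOt-Bu (2.0 equiv per 1), DMSO, 25 °C; then 2, 80 °C; aq. HCl work-up
Reagents that add atoms: none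
Why: SNAr (addition–elimination) at the fluorine-bearing carbon activated by the ortho formyl group, in which the phenoxide meta to nitro, the more basic and more nucleophilic oxygen of the dianion, attacks, while any isomer arylated on the other oxygen may drift to the same product by Smiles rearrangement because this releases the better stabilised para-nitrophenoxide.

Step 2
Reactants: 3 2-(2-hydroxy-5-nitrophenoxy)benzaldehyde
Product: 4 2-(3-bromo-2-hydroxy-5-nitrophenoxy)benzaldehyde
Conditions: Br2 (1.05 equiv), NaOAc (1.2 equiv), AcOH, 20–40 °C
Reagents that add atoms: bromine, BrBr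
Why: Electrophilic aromatic bromination directed by the free ring B hydroxyl to B5, its only open ortho position (the para position is held by the nitro group), while the other ring, which carries a formyl group and only a diaryl ether oxygen as donor, should react far more slowly.

Step 3
Reactants: 4 2-(3-bromo-2-hydroxy-5-nitrophenoxy)benzaldehyde
Product: 5 2-bromo-6-(2-formylphenoxy)-4-nitrophenyl methanesulfonate
Conditions: MsCl (1.3 equiv), Et3N (1.6 equiv), CH2Cl2, 0 °C
Reagents that add atoms: methanesulfonyl chloride, CS(=O)(=O)Cl
Why: O-Sulfonylation of a phenol; the molecule has a single hydroxyl group at this stage, so the B6 oxygen is masked without any need to tell two phenols apart.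

Step 4
Reactants: 5 2-bromo-6-(2-formylphenoxy)-4-nitrophenyl methanesulfonate
Product: 7 2-bromo-6-(2-hydroxyphenoxy)-4-nitrophenyl methanesulfonate, via aryl formate 6 (not isolated)
Conditions: mCPBA (1.5 equiv), CH2Cl2, 25–40 °C; then HCl (cat.), MeOH, 25 °C
Reagents that add atoms: 3-chloroperoxybenzoic acid (mCPBA), OOC(=O)c1cccc(Cl)c1
Why: Baeyer–Villiger oxidation of an aryl aldehyde (Dakin-type), in which the aryl group bearing the ortho aryloxy donor migrates in the peracid adduct to give the formate, which is then methanolysed under acid so that the nitro-activated mesylate never meets base.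

Step 5
Reactants: 7 2-bromo-6-(2-hydroxyphenoxy)-4-nitrophenyl methanesulfonate
Product: 8 2-bromo-6-(3,5-dibromo-2-hydroxyphenoxy)-4-nitrophenyl methanesulfonate
Conditions: Br2 (2.1 equiv), AcOH, 20 °C
Reagents that add atoms: bromine, BrBr
Why: Electrophilic aromatic bromination ortho (ring A position 3) and para (ring A position 5) to the new ring A hydroxyl, the strongest donor in the molecule, while ring B, carrying nitro, bromine and sulfonyloxy groups, is inert.

Step 6
Reactants: 8 2-bromo-6-(3,5-dibromo-2-hydroxyphenoxy)-4-nitrophenyl methanesulfonate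
Product: 9 2-bromo-6-(3,5-dibromo-2-methoxyphenoxy)-4-nitrophenyl methanesulfonate
Conditions: TMSCHN2 (2 M in hexanes, 3 equiv), MeOH–toluene (1:3), 0 → 25 °C
Reagents that add atoms: trimethylsilyldiazomethane, C[Si](C)(C)C=[N+]=[N-]
Why: O-Methylation of an acidic phenol by a diazoalkane, which needs no base and so keeps a free phenoxide away from the nitro-activated mesylate on B6.

Step 7
Reactants: 9 2-bromo-6-(3,5-dibromo-2-methoxyphenoxy)-4-nitrophenyl methanesulfonate
Product: 10 4-amino-2-bromo-6-(3,5-dibromo-2-methoxyphenoxy)phenyl methanesulfonate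
Conditions: Fe powder (5 equiv), NH4Cl, EtOH–H2O (4:1), 75 °C
Reagents that add atoms: none
Why: Béchamp-type reduction of the nitroarene by zerovalent iron under nearly neutral conditions that leave the aryl bromides, the methyl ether and the aryl mesylate intact.

Step 8
Reactants: 10 4-amino-2-bromo-6-(3,5-dibromo-2-methoxyphenoxy)phenyl methanesulfonate
Product: 11 4-amino-2,3,5-tribromo-6-(3,5-dibromo-2-methoxyphenoxy)phenyl methanesulfonate
Conditions: Br2 (2.1 equiv), NaOAc (2.5 equiv), AcOH, 15–20 °C; aq. NaHSO3 quench
Reagents that add atoms: bromine, BrBr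
Why: Electrophilic aromatic substitution: bromine attacks B2 and B4 of ring B, the arenium ions being stabilised by the amino nitrogen on B3 (ortho to both sites) and by the ether oxygen on B1 (ortho to B2, para to B4), and proton loss restores the arene. The closest known reaction type is the exhaustive ortho-bromination of para-substituted anilines with bromine in buffered acetic acid. No ring is closed and no stereocentre is formed. The selectivity required is substitution at B2 and B4 and nowhere else; on ring B this follows because B6, para to nitrogen, carries the sulfonyloxy group and B5 carries bromine, and because the mesylated oxygen is too weak a donor to direct and cannot be oxidised to a quinone imine. Ring A should stay untouched since its positions 3 and 5, the sites its methoxy group would activate, are filled and the two bromines deactivate its remaining positions 4 and 6. NaOAc removes HBr so that the weakly basic aniline stays unprotonated and the second, more crowded substitution can go to completion.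

Step 9
Reactants: 11 4-amino-2,3,5-tribromo-6-(3,5-dibromo-2-methoxyphenoxy)phenyl methanesulfonate
Product: 13 2,3,5-tribromo-6-(3,5-dibromo-2-methoxyphenoxy)phenyl methanesulfonate, via arenediazonium hydrogen sulfate 12 (not isolated)
Conditions: NaNO2 (1.3 equiv), conc. H2SO4, AcOH, 5–15 °C; then 50% aq. H3PO2 (10 equiv), 0 → 25 °C
Reagents that add atoms: none
Why: Diazotisation of a weakly basic 2,6-dibromoaniline with nitrosylsulfuric acid followed by hydrodediazoniation with hypophosphorous acid (radical chain hydrogen transfer to the aryl radical), the classical way to remove an amino group flanked by two halogens, run without chloride so that no halide can displace an ortho bromine of the diazonium ion.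

Step 10
Reactants: 13 2,3,5-tribromo-6-(3,5-dibromo-2-methoxyphenoxy)phenyl methanesulfonate
Product: 14 2,3,5-tribromo-6-(3,5-dibromo-2-methoxyphenoxy)phenol
Conditions: KOH (5 equiv), MeOH–H2O (4:1), 60 °C; aq. HCl work-up
Reagents that add atoms: none
Why: Alkaline cleavage of an aryl sulfonate at the sulfur–oxygen bond, eased by the good leaving-group ability of the tribrominated phenoxide, under conditions that leave the aryl bromides, the methyl ether and the diaryl ether alone.

Compound list
1 | 4-nitrocatechol (4-nitrobenzene-1,2-diol) | Oc1ccc(cc1O)[N+](=O)[O-] | starting material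
2 | 2-fluorobenzaldehyde | O=Cc1ccccc1F | starting material
3 | 2-(2-hydroxy-5-nitrophenoxy)benzaldehyde | O=Cc1ccccc1Oc1cc(ccc1O)[N+](=O)[O-] | intermediate
4 | 2-(3-bromo-2-hydroxy-5-nitrophenoxy)benzaldehyde | O=Cc1ccccc1Oc1cc(cc(Br)c1O)[N+](=O)[O-] | intermediate
5 | 2-bromo-6-(2-formylphenoxy)-4-nitrophenyl methanesulfonate | CS(=O)(=O)Oc1c(Br)cc(cc1Oc1ccccc1C=O)[N+](=O)[O-] | intermediate
6 | 2-[3-bromo-2-(methanesulfonyloxy)-5-nitrophenoxy]phenyl formate | CS(=O)(=O)Oc1c(Br)cc(cc1Oc1ccccc1OC=O)[N+](=O)[O-] | intermediate (not isolated)
7 | 2-bromo-6-(2-hydroxyphenoxy)-4-nitrophenyl methanesulfonate | CS(=O)(=O)Oc1c(Br)cc(cc1Oc1ccccc1O)[N+](=O)[O-] | intermediate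
8 | 2-bromo-6-(3,5-dibromo-2-hydroxyphenoxy)-4-nitrophenyl methanesulfonate | CS(=O)(=O)Oc1c(Br)cc(cc1Oc1cc(Br)cc(Br)c1O)[N+](=O)[O-] | intermediate
9 | 2-bromo-6-(3,5-dibromo-2-methoxyphenoxy)-4-nitrophenyl methanesulfonate | COc1c(Br)cc(Br)cc1Oc1cc(cc(Br)c1OS(C)(=O)=O)[N+](=O)[O-] | intermediate
10 | 4-amino-2-bromo-6-(3,5-dibromo-2-methoxyphenoxy)phenyl methanesulfonate | COc1c(Br)cc(Br)cc1Oc1cc(N)cc(Br)c1OS(C)(=O)=O | intermediate
11 | 4-amino-2,3,5-tribromo-6-(3,5-dibromo-2-methoxyphenoxy)phenyl methanesulfonate | COc1c(Br)cc(Br)cc1Oc1c(Br)c(N)c(Br)c(Br)c1OS(C)(=O)=O | intermediate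
12 | 2,3,6-tribromo-5-(3,5-dibromo-2-methoxyphenoxy)-4-(methanesulfonyloxy)benzenediazonium hydrogen sulfate | COc1c(Br)cc(Br)cc1Oc1c(Br)c([N+]#N)c(Br)c(Br)c1OS(C)(=O)=O.OS(=O)(=O)[O-] | intermediate (not isolated)
13 | 2,3,5-tribromo-6-(3,5-dibromo-2-methoxyphenoxy)phenyl methanesulfonate | COc1c(Br)cc(Br)cc1Oc1c(Br)cc(Br)c(Br)c1OS(C)(=O)=O | intermediate
14 | 2,3,5-tribromo-6-(3,5-dibromo-2-methoxyphenoxy)phenol | COc1c(Br)cc(Br)cc1Oc1c(Br)cc(Br)c(Br)c1O | target

Total step count: 10
Longest linear sequence: 10 steps (the route is linear from 1 and 2 to 14)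

Steps most likely to fail

Step 4. In the peracid adduct, hydride may migrate instead of the aryl group, because the ether oxygen is attached to a very electron-poor ring B; the aldehyde would then end as a benzoic acid. The activated mesylate may also be lost while the formate is cleaved. The fallback sets out from 3, whose ring B still carries a free hydroxyl and nothing base-labile, and performs the oxidation there. mCPBA in CH2Cl2 should give 2-(2-hydroxy-5-nitrophenoxy)phenyl formate F3, which is cleaved without isolation (HCl, MeOH) to 2-(2-hydroxy-5-nitrophenoxy)phenol F4. Bromine (3 equiv) in AcOH should then fill positions 3 and 5 of ring A and B5 in one operation and give 2,4-dibromo-6-(3-bromo-2-hydroxy-5-nitrophenoxy)phenol F5. One equivalent each of Et3N and MsCl at −30 °C should sulfonylate the more acidic, preferentially ionised bromonitrophenol, and the route is rejoined at 8.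

Step 1. Arylation may occur at the oxygen para to nitro or at both oxygens, and the aldehyde may suffer base-induced side reactions. The fallback sets out from 2 and fixes the regiochemistry in the coupling partner instead of in the dianion. 2-Methoxy-5-nitrophenol F1 (purchased; its free hydroxyl is meta to nitro) is arylated with 2 (K2CO3, DMF, 100 °C) to 2-(2-methoxy-5-nitrophenoxy)benzaldehyde F2. The methyl ether para to nitro is then cleaved by chloride (LiCl, DMF, 140 °C; substitution at the methyl carbon with the para-nitrophenoxide as leaving group), which leads back to 3.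

Step 6. Methylation of the hindered phenol may be slow under neutral conditions. If base is then needed, the ring A phenoxide may displace the nitro-activated mesylate on B6 (closure to a dibenzodioxin) or take over the sulfonyl group. The fallback sets out from 8 and reduces the nitro group first, so that the mesylate is no longer activated. Fe/NH4Cl should give 4-amino-2-bromo-6-(3,5-dibromo-2-hydroxyphenoxy)phenyl methanesulfonate F6. Br2 (2 equiv) in AcOH should brominate B2 and B4 as in step 8, since ring A has no free position ortho or para to its hydroxyl, and give 4-amino-2,3,5-tribromo-6-(3,5-dibromo-2-hydroxyphenoxy)phenyl methanesulfonate F7. MeI/K2CO3 in acetone should then methylate the phenol only, the amine being flanked by two bromines, and the route is rejoined at 11.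

Further compounds
F1 | step 1 | 2-methoxy-5-nitrophenol | COc1ccc(cc1O)[N+](=O)[O-]
F2 | step 1 | 2-(2-methoxy-5-nitrophenoxy)benzaldehyde | COc1ccc(cc1Oc1ccccc1C=O)[N+](=O)[O-]
F3 | step 4 | 2-(2-hydroxy-5-nitrophenoxy)phenyl formate | O=COc1ccccc1Oc1cc(ccc1O)[N+](=O)[O-]
F4 | step 4 | 2-(2-hydroxy-5-nitrophenoxy)phenol | Oc1ccccc1Oc1cc(ccc1O)[N+](=O)[O-]
F5 | step 4 | 2,4-dibromo-6-(3-bromo-2-hydroxy-5-nitrophenoxy)phenol | Oc1c(Br)cc(Br)cc1Oc1cc(cc(Br)c1O)[N+](=O)[O-]
F6 | step 6 | 4-amino-2-bromo-6-(3,5-dibromo-2-hydroxyphenoxy)phenyl methanesulfonate | CS(=O)(=O)Oc1c(Br)cc(N)cc1Oc1cc(Br)cc(Br)c1O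
F7 | step 6 | 4-amino-2,3,5-tribromo-6-(3,5-dibromo-2-hydroxyphenoxy)phenyl methanesulfonate | CS(=O)(=O)Oc1c(Br)c(Br)c(N)c(Br)c1Oc1cc(Br)cc(Br)c1O
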